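**Strategy.** Ring C is opened between C2 and C3. In the flavanone C2 is bonded to O1 and is benzylic to ring B, so in an open-chain precursor it is the CH2 of an aryl benzyl ether, whose C–H bonds are hydridic. An α-diazoketone on ring A, ortho to this ether, supplies C3 and C4: a chiral dirhodium carboxylate turns it into a carbenoid that inserts into one of the two enantiotopic benzylic C–H bonds, closing ring C and setting the (2S) centre in one operation. The achiral precursor comes from Mitsunobu union of a MOM-protected diprenylbenzyl alcohol with a MOM-protected 2-hydroxyacetophenone, then diazo transfer.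

Key step: step 7

The prolinate catalyst of step 7 is defined as the enantiomer that gives the (2S) product; either mirror image can be made from the corresponding proline. (MOM = methoxymethyl; the target is the (2S)-flavanone.)

**Step 1**
Reactants: 1 3,5-dibromo-4-hydroxybenzaldehyde
Product: 2 3,5-dibromo-4-(methoxymethoxy)benzaldehyde
Conditions: MOMCl, K2CO3, acetone, 0 °C to rt
Reagents that add atoms: chloromethyl methyl ether, COCCl
Why: Williamson-type O-alkylation of the acidic 2,6-dibromophenoxide by the very reactive chloromethyl ether should give the MOM acetal and leave the aldehyde untouched.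

**Step 2**
Reactants: 2 3,5-dibromo-4-(methoxymethoxy)benzaldehyde
Product: 3 4-(methoxymethoxy)-3,5-bis(3-methylbut-2-en-1-yl)benzaldehyde
Conditions: tributyl(3-methylbut-2-en-1-yl)stannane (2.6 equiv), Pd(PPh3)4 (10 mol %), DMF, 100 °C
Reagents that add atoms: tributyl(3-methylbut-2-en-1-yl)stannane, CCCC[Sn](CCCC)(CCCC)CC=C(C)C
Why: Twofold Stille cross-coupling: oxidative addition of zerovalent palladium into the aldehyde-activated C–Br bonds, allyl transfer from tin and reductive elimination at the less hindered allyl terminus should give the two linear prenyl groups, with acetal and aldehyde inert.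

**Step 3**
Reactants: 3 4-(methoxymethoxy)-3,5-bis(3-methylbut-2-en-1-yl)benzaldehyde
Product: 4 [4-(methoxymethoxy)-3,5-bis(3-methylbut-2-en-1-yl)phenyl]methanol
Conditions: NaBH4, MeOH, 0 °C
Reagents that add atoms: none
Why: Borohydride reduction of the aryl aldehyde should give the primary benzylic alcohol without touching the trisubstituted alkenes or the acetal.

**Step 4**
Reactants: 5 1-(2,4-dihydroxyphenyl)ethan-1-one
Product: 6 1-[2-hydroxy-4-(methoxymethoxy)phenyl]ethan-1-one
Conditions: MOMCl (1.05 equiv), K2CO3, acetone, rt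
Reagents that add atoms: chloromethyl methyl ether, COCCl
Why: Selective Williamson-type alkylation: the 2-OH is held in a hydrogen bond to the acetyl carbonyl, so the more acidic and accessible 4-OH should be the one protected.

**Step 5**
Reactants: 4 [4-(methoxymethoxy)-3,5-bis(3-methylbut-2-en-1-yl)phenyl]methanol; 6 1-[2-hydroxy-4-(methoxymethoxy)phenyl]ethan-1-one
Product: 7 1-[2-{[4-(methoxymethoxy)-3,5-bis(3-methylbut-2-en-1-yl)phenyl]methoxy}-4-(methoxymethoxy)phenyl]ethan-1-one
Conditions: PPh3, DIAD, THF, 0 °C to rt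
Reagents that add atoms: none
Why: Mitsunobu etherification: the phenol protonates the betaine and then displaces the oxyphosphonium group of the primary benzylic alcohol under neutral conditions that spare both acetals; no stereocentre is involved.

**Step 6**
Reactants: 7 1-[2-{[4-(methoxymethoxy)-3,5-bis(3-methylbut-2-en-1-yl)phenyl]methoxy}-4-(methoxymethoxy)phenyl]ethan-1-one
Product: 9 2-diazo-1-[2-{[4-(methoxymethoxy)-3,5-bis(3-methylbut-2-en-1-yl)phenyl]methoxy}-4-(methoxymethoxy)phenyl]ethan-1-one, via trifluoroacetyl diketone 8 (not isolated)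
Conditions: LiHMDS, THF, −78 °C; CF3CO2CH2CF3; aq. HCl quench; then MsN3, Et3N, H2O, MeCN, rt
Reagents that add atoms: methanesulfonyl azide, CS(=O)(=O)N=[N+]=[N-] (the two diazo nitrogens of 9); 2,2,2-trifluoroethyl trifluoroacetate, O=C(OCC(F)(F)F)C(F)(F)F (the trifluoroacetyl group of 8 only, lost again on the way to 9)
Why: Detrifluoroacetylative Regitz diazo transfer: the lithium enolate of the methyl ketone (the only enolisable position) is C-trifluoroacetylated in a Claisen condensation, and the activated diketone 8 takes the diazo group from the sulfonyl azide while the trifluoroacetyl group leaves as the N-sulfonyl amide.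

**Step 7**
Reactants: 9 2-diazo-1-[2-{[4-(methoxymethoxy)-3,5-bis(3-methylbut-2-en-1-yl)phenyl]methoxy}-4-(methoxymethoxy)phenyl]ethan-1-one
Product: 10 (2S)-7-(methoxymethoxy)-2-[4-(methoxymethoxy)-3,5-bis(3-methylbut-2-en-1-yl)phenyl]-2,3-dihydro-4H-1-benzopyran-4-one
Conditions: Rh2(BSP)4 [dirhodium tetrakis(N-benzenesulfonylprolinate)] (2 mol %, its enantiomer chosen for the (2S)-ketone), CH2Cl2, 0 °C to rt, slow addition of 9 to about 0.01 M
Reagents that add atoms: none
Why: The divalent-rhodium carboxylate expels N2 from 9 to give an electrophilic rhodium carbenoid at the future C3, which inserts into a C–H bond of the OCH2Ar group (the future C2) through a three-centre, hydride-transfer-like transition state that forms the C2–C3 bond and returns the catalyst (intramolecular carbenoid C–H insertion). The closest known reaction type is the cyclisation of ortho-alkoxyaryl diazoketones to chroman-4-ones with chiral dirhodium carboxylates, applied here to a benzylic ether. Ring C closes as a six-membered ring by 1,6-insertion through a chair-like cyclic transition state made of the carbenoid carbon, C4, C4a, C8a, O1 and C2; the usually preferred 1,5-mode has no C–H to offer because that position is O1. The new stereocentre C2 is set under catalyst control: the chiral prolinate ligands decide which of the two enantiotopic benzylic hydrogens is replaced, with the aryl group of ring B pseudo-equatorial. The step needs insertion to win over attack of the carbenoid on O1 (oxonium ylide and [1,2]-benzyl shift), on the prenyl double bonds (cyclopropanation) and on ring B; this is secured by the doubly activated C–H bond (α to oxygen and benzylic to an electron-rich ring), by the poor basicity of the aryl ether oxygen conjugated to the acyl-bearing ring A, by the choice of a rhodium carboxylate, which favours insertion where copper catalysts favour ylides, by the distance of the alkenes (reachable only through rings of eleven or more members) and by high dilution. C2 is the only stereocentre formed and should be configurationally stable under these neutral conditions; the enantiomeric purity can be raised by recrystallisation of 10 if needed.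

**Step 8**
Reactants: 10 (2S)-7-(methoxymethoxy)-2-[4-(methoxymethoxy)-3,5-bis(3-methylbut-2-en-1-yl)phenyl]-2,3-dihydro-4H-1-benzopyran-4-one
Product: 11 abyssinone-IV, (2S)-7-hydroxy-2-[4-hydroxy-3,5-bis(3-methylbut-2-en-1-yl)phenyl]-2,3-dihydro-4H-1-benzopyran-4-one
Conditions: 3 M aq. HCl, MeOH, rt to 40 °C, stopped at full conversion
Reagents that add atoms: none
Why: Acid-catalysed acetal exchange with methanol (MOM cleavage) should free both phenols under exposure short and mild enough that ring C stays closed, the prenyl groups do not add to the new phenol, and C2 is untouched.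

**Compound list**
1 | 3,5-dibromo-4-hydroxybenzaldehyde | O=Cc1cc(Br)c(O)c(Br)c1 | starting material
2 | 3,5-dibromo-4-(methoxymethoxy)benzaldehyde | COCOc1c(Br)cc(C=O)cc1Br | intermediate
3 | 4-(methoxymethoxy)-3,5-bis(3-methylbut-2-en-1-yl)benzaldehyde | COCOc1c(CC=C(C)C)cc(C=O)cc1CC=C(C)C | intermediate
4 | [4-(methoxymethoxy)-3,5-bis(3-methylbut-2-en-1-yl)phenyl]methanol | COCOc1c(CC=C(C)C)cc(CO)cc1CC=C(C)C | intermediate
5 | 1-(2,4-dihydroxyphenyl)ethan-1-one (2,4-dihydroxyacetophenone) | CC(=O)c1ccc(O)cc1O | starting material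
6 | 1-[2-hydroxy-4-(methoxymethoxy)phenyl]ethan-1-one | CC(=O)c1ccc(OCOC)cc1O | intermediate
7 | 1-[2-{[4-(methoxymethoxy)-3,5-bis(3-methylbut-2-en-1-yl)phenyl]methoxy}-4-(methoxymethoxy)phenyl]ethan-1-one | CC(=O)c1ccc(OCOC)cc1OCc1cc(CC=C(C)C)c(OCOC)c(CC=C(C)C)c1 | intermediate
8 | 4,4,4-trifluoro-1-[2-{[4-(methoxymethoxy)-3,5-bis(3-methylbut-2-en-1-yl)phenyl]methoxy}-4-(methoxymethoxy)phenyl]butane-1,3-dione (trifluoroacetyl diketone, formed in the flask in step 6, not isolated) | O=C(CC(=O)C(F)(F)F)c1ccc(OCOC)cc1OCc1cc(CC=C(C)C)c(OCOC)c(CC=C(C)C)c1 | intermediate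
9 | 2-diazo-1-[2-{[4-(methoxymethoxy)-3,5-bis(3-methylbut-2-en-1-yl)phenyl]methoxy}-4-(methoxymethoxy)phenyl]ethan-1-one | [N-]=[N+]=CC(=O)c1ccc(OCOC)cc1OCc1cc(CC=C(C)C)c(OCOC)c(CC=C(C)C)c1 | intermediate
10 | (2S)-7-(methoxymethoxy)-2-[4-(methoxymethoxy)-3,5-bis(3-methylbut-2-en-1-yl)phenyl]-2,3-dihydro-4H-1-benzopyran-4-one | CC(C)=CCc1cc([C@@H]2CC(=O)c3ccc(OCOC)cc3O2)cc(CC=C(C)C)c1OCOC | intermediate
11 | abyssinone-IV, (2S)-7-hydroxy-2-[4-hydroxy-3,5-bis(3-methylbut-2-en-1-yl)phenyl]-2,3-dihydro-4H-1-benzopyran-4-one | CC(C)=CCc1cc([C@@H]2CC(=O)c3ccc(O)cc3O2)cc(CC=C(C)C)c1O | target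

**Step count.** Total: 8 steps. Longest linear sequence: 7 steps (steps 1, 2, 3, 5, 6, 7, 8); step 4 prepares the second fragment.

**Steps most likely to fail**

Step 7. The chiral carbenoid of an acceptor-only diazoketone may discriminate poorly between the two enantiotopic benzylic hydrogens, and part of it may be diverted to the ether oxygen (ylide formation followed by benzyl shift). The fallback separates ring closure from stereocontrol. It sets out from 9, which is cyclised by the same C–H insertion with achiral Rh2(OAc)4 (CH2Cl2, rt, slow addition) to racemic 7-(methoxymethoxy)-2-[4-(methoxymethoxy)-3,5-bis(3-methylbut-2-en-1-yl)phenyl]-2,3-dihydro-4H-1-benzopyran-4-one F1. A kinetic resolution by Noyori asymmetric transfer hydrogenation follows (RuCl[(R,R)-TsDPEN](p-cymene), HCO2H/Et3N, EtOAc, rt, stopped a little beyond half conversion). By analogy with aryl ketone reductions it should reduce the (2R)-ketone to the cis-alcohol (2R,4R)-7-(methoxymethoxy)-2-[4-(methoxymethoxy)-3,5-bis(3-methylbut-2-en-1-yl)phenyl]-3,4-dihydro-2H-1-benzopyran-4-ol F2 and leave the (2S)-ketone, which is separated by chromatography. The prenyl alkenes are inert to transfer hydrogenation. The fallback comes back to the route at 10.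

Step 2. The prenyl group may be transferred with allylic transposition (1,1-dimethylallyl isomers), and the second coupling may stall next to the first prenyl group. The fallback builds the prenyl groups by metathesis instead. It sets out from 2, which is coupled twice with allyltributylstannane (Pd(PPh3)4, DMF, 90 °C), where no regiochemical choice exists, to give 4-(methoxymethoxy)-3,5-di(prop-2-en-1-yl)benzaldehyde F3. Twofold olefin cross-metathesis with excess 2-methylbut-2-ene (second-generation Grubbs catalyst, CH2Cl2, 40 °C) should turn both allyl groups into prenyl groups. The fallback comes back to the route at 3.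

Step 8. During the time needed to cleave both acetals, acid may open and reclose ring C (erosion of the C2 configuration) or add the freed 4'-phenol to a neighbouring prenyl double bond. The fallback removes all acid from the end of the route by carrying silyl ethers instead of MOM ethers. It sets out from 3 and 5 and comes back at 11.
- 3 loses its MOM group at the achiral aldehyde stage (aq. HCl, MeOH, 40 °C), where the 4-formylphenol is a poor nucleophile and no stereocentre exists, to give 4-hydroxy-3,5-bis(3-methylbut-2-en-1-yl)benzaldehyde F4.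
- Silylation (TBSCl, imidazole, DMF) gives 4-[(tert-butyldimethylsilyl)oxy]-3,5-bis(3-methylbut-2-en-1-yl)benzaldehyde F5, and NaBH4 in MeOH gives {4-[(tert-butyldimethylsilyl)oxy]-3,5-bis(3-methylbut-2-en-1-yl)phenyl}methanol F6.
- 5 is silylated selectively at 4-OH (TIPSCl, imidazole, CH2Cl2) to 1-{2-hydroxy-4-[(triisopropylsilyl)oxy]phenyl}ethan-1-one F7.
- Mitsunobu coupling of the two (PPh3, DIAD, THF) gives 1-[2-({4-[(tert-butyldimethylsilyl)oxy]-3,5-bis(3-methylbut-2-en-1-yl)phenyl}methoxy)-4-[(triisopropylsilyl)oxy]phenyl]ethan-1-one F8.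
- The diazo transfer of step 6 passes through the trifluoroacetyl diketone 4,4,4-trifluoro-1-[2-({4-[(tert-butyldimethylsilyl)oxy]-3,5-bis(3-methylbut-2-en-1-yl)phenyl}methoxy)-4-[(triisopropylsilyl)oxy]phenyl]butane-1,3-dione F9 (not isolated) to 2-diazo-1-[2-({4-[(tert-butyldimethylsilyl)oxy]-3,5-bis(3-methylbut-2-en-1-yl)phenyl}methoxy)-4-[(triisopropylsilyl)oxy]phenyl]ethan-1-one F10.
- The C–H insertion of step 7 gives (2S)-2-{4-[(tert-butyldimethylsilyl)oxy]-3,5-bis(3-methylbut-2-en-1-yl)phenyl}-7-[(triisopropylsilyl)oxy]-2,3-dihydro-4H-1-benzopyran-4-one F11.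
- Bu4NF buffered with AcOH (THF, 0 °C) removes both silyl groups and gives 11.

**Further compounds**
F1 | step 7 | racemic 7-(methoxymethoxy)-2-[4-(methoxymethoxy)-3,5-bis(3-methylbut-2-en-1-yl)phenyl]-2,3-dihydro-4H-1-benzopyran-4-one | CC(C)=CCc1cc(C2CC(=O)c3ccc(OCOC)cc3O2)cc(CC=C(C)C)c1OCOC
F2 | step 7 | (2R,4R)-7-(methoxymethoxy)-2-[4-(methoxymethoxy)-3,5-bis(3-methylbut-2-en-1-yl)phenyl]-3,4-dihydro-2H-1-benzopyran-4-ol | CC(C)=CCc1cc([C@H]2C[C@@H](O)c3ccc(OCOC)cc3O2)cc(CC=C(C)C)c1OCOC
F3 | step 2 | 4-(methoxymethoxy)-3,5-di(prop-2-en-1-yl)benzaldehyde | COCOc1c(CC=C)cc(C=O)cc1CC=C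
F4 | step 8 | 4-hydroxy-3,5-bis(3-methylbut-2-en-1-yl)benzaldehyde | O=Cc1cc(CC=C(C)C)c(O)c(CC=C(C)C)c1
F5 | step 8 | 4-[(tert-butyldimethylsilyl)oxy]-3,5-bis(3-methylbut-2-en-1-yl)benzaldehyde | O=Cc1cc(CC=C(C)C)c(O[Si](C)(C)C(C)(C)C)c(CC=C(C)C)c1
F6 | step 8 | {4-[(tert-butyldimethylsilyl)oxy]-3,5-bis(3-methylbut-2-en-1-yl)phenyl}methanol | OCc1cc(CC=C(C)C)c(O[Si](C)(C)C(C)(C)C)c(CC=C(C)C)c1
F7 | step 8 | 1-{2-hydroxy-4-[(triisopropylsilyl)oxy]phenyl}ethan-1-one | CC(=O)c1ccc(O[Si](C(C)C)(C(C)C)C(C)C)cc1O
F8 | step 8 | 1-[2-({4-[(tert-butyldimethylsilyl)oxy]-3,5-bis(3-methylbut-2-en-1-yl)phenyl}methoxy)-4-[(triisopropylsilyl)oxy]phenyl]ethan-1-one | CC(=O)c1ccc(O[Si](C(C)C)(C(C)C)C(C)C)cc1OCc1cc(CC=C(C)C)c(O[Si](C)(C)C(C)(C)C)c(CC=C(C)C)c1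
F9 | step 8 | 4,4,4-trifluoro-1-[2-({4-[(tert-butyldimethylsilyl)oxy]-3,5-bis(3-methylbut-2-en-1-yl)phenyl}methoxy)-4-[(triisopropylsilyl)oxy]phenyl]butane-1,3-dione | O=C(CC(=O)C(F)(F)F)c1ccc(O[Si](C(C)C)(C(C)C)C(C)C)cc1OCc1cc(CC=C(C)C)c(O[Si](C)(C)C(C)(C)C)c(CC=C(C)C)c1
F10 | step 8 | 2-diazo-1-[2-({4-[(tert-butyldimethylsilyl)oxy]-3,5-bis(3-methylbut-2-en-1-yl)phenyl}methoxy)-4-[(triisopropylsilyl)oxy]phenyl]ethan-1-one | [N-]=[N+]=CC(=O)c1ccc(O[Si](C(C)C)(C(C)C)C(C)C)cc1OCc1cc(CC=C(C)C)c(O[Si](C)(C)C(C)(C)C)c(CC=C(C)C)c1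
F11 | step 8 | (2S)-2-{4-[(tert-butyldimethylsilyl)oxy]-3,5-bis(3-methylbut-2-en-1-yl)phenyl}-7-[(triisopropylsilyl)oxy]-2,3-dihydro-4H-1-benzopyran-4-one | CC(C)=CCc1cc([C@@H]2CC(=O)c3ccc(O[Si](C(C)C)(C(C)C)C(C)C)cc3O2)cc(CC=C(C)C)c1O[Si](C)(C)C(C)(C)C
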